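## Retrosynthetic overview

1. Target 24 ⇐ hydroxyl-directed epoxidation of the (Z)-C1=C10 olefin of diol 23 ⇐ acetonide cleavage and C8 angeloylation of macrocyclic α-methylene lactone 20.
2. The ten-membered carbocycle (second ring) ⇐ ring-closing metathesis of diene 19 (C1=C10). The γ-lactone (first ring) ⇐ Pd-catalysed cyclocarbonylation of homopropargylic alcohol 18 (C11–C12). The oxirane is formed last.
3. Key C6–C7 bond ⇐ iridium-catalysed redox-neutral C–H propargylation that joins West alcohol 7 and East carbonate 14 (sets C6 and C7).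
4. West fragment 7 ⇐ α-methylene-γ-butyrolactone 1 (Sharpless kinetic resolution sets C3 and C4). East fragment 14 ⇐ methyl (R)-glycidate 8 (C8 from the chiral pool, C7 by Noyori reduction).
5. The angelate is brought in as preformed mixed anhydride 16 from angelic acid 15.

Assumption: the target is read as the 12,6-olide with the ester at C8, and compounds 17–24, F3 and F4 are described with germacrane numbering (C1–C10 ring carbons, C11–C13 lactone carbons, C14 on C10, C15 on C4). The same C-numbers are used in the "Why" lines.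

## Route

**West fragment**

Step 1
Reactants: 1 3-methylideneoxolan-2-one
Product: 2 3-methylideneoxolan-2-ol (racemic lactol)
Conditions: i-Bu2AlH (1.1 equiv), CH2Cl2, −78 °C; then H2O
Reagents that add atoms: none
Why: Partial hydride reduction of the lactone stops at the aluminium hemiacetal at −78 °C (1,2-reduction); no lasting stereocenter is made.

Step 2
Reactants: 2 3-methylideneoxolan-2-ol
Product: 3 rac-3-methylidenehept-6-ene-1,4-diol
Conditions: CH2=CHCH2MgBr (2.5 equiv), THF, 0 → 23 °C; then H2O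
Reagents that add atoms: allylmagnesium bromide, C=CC[Mg]Br
Why: Grignard 1,2-addition to the open hydroxy-enal form of the lactol; the new carbinol (C3) is racemic and is resolved in step 4.

Step 3
Reactants: 3 rac-3-methylidenehept-6-ene-1,4-diol
Product: 4 rac-4-hydroxy-3-methylidenehept-6-en-1-yl 2,2-dimethylpropanoate
Conditions: t-BuCOCl (1.05 equiv), pyridine, CH2Cl2, −20 °C
Reagents that add atoms: pivaloyl chloride, CC(C)(C)C(Cl)=O
Why: Sterically selective acylation of the primary over the secondary allylic hydroxyl; it frees the allylic alcohol as the only titanium-binding site for step 4.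

Step 4
Reactants: 4 rac-4-hydroxy-3-methylidenehept-6-en-1-yl 2,2-dimethylpropanoate
Product: 5 2-{(2R)-2-[(1S)-1-hydroxybut-3-en-1-yl]oxiran-2-yl}ethyl 2,2-dimethylpropanoate
Conditions: Ti(O-i-Pr)4 (15 mol %), L-(+)-diisopropyl tartrate (18 mol %), t-BuOOH (0.45 equiv), 4 Å molecular sieves, CH2Cl2, −20 °C
Reagents that add atoms: tert-butyl hydroperoxide, CC(C)(C)OO
Why: Sharpless asymmetric epoxidation run as a kinetic resolution: the (S)-alcohol reacts fast with the L-(+)-tartrate catalyst and gives the erythro epoxy alcohol, which fixes C3 and the C4–O configuration; the (R)-alcohol is left and separated.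

Step 5
Reactants: 5 2-{(2R)-2-[(1S)-1-hydroxybut-3-en-1-yl]oxiran-2-yl}ethyl 2,2-dimethylpropanoate
Product: 6 (3S,4S)-3-methylhept-6-ene-1,3,4-triol
Conditions: LiAlH4 (3 equiv), THF, 0 → 23 °C; then H2O
Reagents that add atoms: none
Why: Hydride opens the 2,2-disubstituted oxirane by SN2 attack at its CH2 terminus (this creates the C15 methyl and leaves the C4–O bond untouched) and reduces the pivalate to the primary alcohol.

Step 6
Reactants: 6 (3S,4S)-3-methylhept-6-ene-1,3,4-triol
Product: 7 2-[(4S,5S)-2,2,4-trimethyl-5-(prop-2-en-1-yl)-1,3-dioxolan-4-yl]ethan-1-ol (West fragment)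
Conditions: Me2C(OMe)2, pyridinium p-toluenesulfonate (cat.), CH2Cl2, 23 °C; then MeOH
Reagents that add atoms: 2,2-dimethoxypropane, COC(C)(C)OC
Why: Thermodynamic acetonide formation prefers the five-membered dioxolane of the vicinal diol over the 4,4-disubstituted dioxane, so the primary alcohol stays free; no stereocenter changes.

**East fragment**

Step 7
Reactants: 8 methyl (2R)-oxirane-2-carboxylate
Product: 9 methyl (2R)-2-hydroxy-4-methylpent-4-enoate
Conditions: CH2=C(CH3)MgBr (1.3 equiv), CuI (10 mol %), THF, −40 °C; then H2O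
Reagents that add atoms: isopropenylmagnesium bromide, C=C(C)[Mg]Br
Why: Copper-catalysed Grignard opening of the glycidate at the unsubstituted C3 (SN2); the C8 stereocenter comes unchanged from the chiral pool.

Step 8
Reactants: 9 methyl (2R)-2-hydroxy-4-methylpent-4-enoate
Product: 10 methyl (2R)-2-[(tert-butyldimethylsilyl)oxy]-4-methylpent-4-enoate
Conditions: TBSCl, imidazole, DMF, 23 °C
Reagents that add atoms: tert-butyldimethylsilyl chloride, CC(C)(C)[Si](C)(C)Cl
Why: Standard silylation of a secondary alcohol; the silyl ether survives every step up to step 17.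

Step 9
Reactants: 10 methyl (2R)-2-[(tert-butyldimethylsilyl)oxy]-4-methylpent-4-enoate
Product: 11 (2R)-2-[(tert-butyldimethylsilyl)oxy]-N-methoxy-N,4-dimethylpent-4-enamide
Conditions: MeNH(OMe)·HCl, i-PrMgCl, THF, −20 °C; then H2O
Reagents that add atoms: N,O-dimethylhydroxylamine hydrochloride, CNOC.Cl
Why: Weinreb amide formation from the ester with the magnesium amide at low temperature, which does not epimerise the α-silyloxy centre.

Step 10
Reactants: 11 (2R)-2-[(tert-butyldimethylsilyl)oxy]-N-methoxy-N,4-dimethylpent-4-enamide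
Product: 12 (4R)-4-[(tert-butyldimethylsilyl)oxy]-6-methyl-1-(trimethylsilyl)hept-6-en-1-yn-3-one
Conditions: HC≡CSiMe3, n-BuLi, THF, −78 °C; then 11, −78 → 0 °C; then H2O
Reagents that add atoms: ethynyltrimethylsilane, C#C[Si](C)(C)C
Why: Weinreb ketone synthesis: the lithium acetylide adds once and the chelated tetrahedral intermediate collapses to the ynone only on work-up.

Step 11
Reactants: 12 (4R)-4-[(tert-butyldimethylsilyl)oxy]-6-methyl-1-(trimethylsilyl)hept-6-en-1-yn-3-one
Product: 13 (3S,4R)-4-[(tert-butyldimethylsilyl)oxy]-6-methyl-1-(trimethylsilyl)hept-6-en-1-yn-3-ol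
Conditions: RuCl[(R,R)-TsDPEN](p-cymene) (2 mol %), i-PrOH, 23 °C
Reagents that add atoms: none
Why: Noyori asymmetric transfer hydrogenation of an ynone; hydride delivery is catalyst-controlled and sets C7 as (S), anti to the C8 silyl ether.

Step 12
Reactants: 13 (3S,4R)-4-[(tert-butyldimethylsilyl)oxy]-6-methyl-1-(trimethylsilyl)hept-6-en-1-yn-3-ol
Product: 14 methyl (3S,4R)-4-[(tert-butyldimethylsilyl)oxy]-6-methyl-1-(trimethylsilyl)hept-6-en-1-yn-3-yl carbonate (East fragment)
Conditions: ClCO2Me, pyridine, CH2Cl2, 0 °C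
Reagents that add atoms: methyl chloroformate, COC(=O)Cl
Why: O-acylation with retention at C7 gives a thermally robust propargylic leaving group.

**Angelate reagent**

Step 13
Reactants: 15 (2Z)-2-methylbut-2-enoic acid (angelic acid)
Product: 16 (2Z)-2-methylbut-2-enoic 2,4,6-trichlorobenzoic anhydride
Conditions: 2,4,6-Cl3C6H2COCl, Et3N, toluene, 23 °C; filter, concentrate
Reagents that add atoms: 2,4,6-trichlorobenzoyl chloride, O=C(Cl)c1c(Cl)cc(Cl)cc1Cl
Why: Yamaguchi mixed-anhydride formation; once the amine salt is filtered off, no nucleophilic amine remains to isomerise the Z-enoate to the tiglate.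

**Fragment union and endgame**

Step 14
Reactants: 7 2-[(4S,5S)-2,2,4-trimethyl-5-(prop-2-en-1-yl)-1,3-dioxolan-4-yl]ethan-1-ol; 14 methyl (3S,4R)-4-[(tert-butyldimethylsilyl)oxy]-6-methyl-1-(trimethylsilyl)hept-6-en-1-yn-3-yl carbonate
Product: 18 (2R,3S,4R)-4-[(tert-butyldimethylsilyl)oxy]-3-ethynyl-6-methyl-1-[(4S,5S)-2,2,4-trimethyl-5-(prop-2-en-1-yl)-1,3-dioxolan-4-yl]hept-6-en-2-ol, via alkynylsilane adduct 17 (not isolated)
Conditions: [Ir(cod)Cl]2 (2.5 mol %), the matched enantiomer of SEGPHOS (5 mol %), 4-cyano-3-nitrobenzoic acid (10 mol %), K3PO4 (20 mol %), THF, 65 °C; then MeOH, K2CO3 (0.2 equiv), 23 °C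
Reagents that add atoms: none
Why: Proposed new method: the cyclometallated iridium–SEGPHOS catalyst dehydrogenates the primary alcohol of 7, the resulting monovalent iridium adds anti-SN2′ to carbonate 14 to give an axially chiral allenyl complex of trivalent iridium, and this adds to the transient aldehyde through a closed six-membered SE2′ transition state, so C6–C7 forms with net inversion at C7 and anti topology (6R,7S), with the ligand enantiomer chosen as the matched one (to be found in a two-run screen); the closest known reactions are the Krische iridium-catalysed transfer-hydrogenative propargylation of alcohols with achiral primary silylpropargyl chlorides and the Marshall Pd/Zn allenylmetal addition, and an enantioenriched secondary propargylic carbonate with a neighbouring stereocenter has not been used in the iridium chemistry; methanolysis then removes the alkynyl silane.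

Step 15
Reactants: 18 (2R,3S,4R)-4-[(tert-butyldimethylsilyl)oxy]-3-ethynyl-6-methyl-1-[(4S,5S)-2,2,4-trimethyl-5-(prop-2-en-1-yl)-1,3-dioxolan-4-yl]hept-6-en-2-ol
Product: 19 (4S,5R)-4-{(1R)-1-[(tert-butyldimethylsilyl)oxy]-3-methylbut-3-en-1-yl}-3-methylidene-5-{[(4S,5S)-2,2,4-trimethyl-5-(prop-2-en-1-yl)-1,3-dioxolan-4-yl]methyl}oxolan-2-one
Conditions: PdI2 (5 mol %), P(n-Bu)3 (10 mol %), CO (8 atm), MeCN, 75 °C
Reagents that add atoms: carbon monoxide, [C-]#[O+]
Why: Norton-type palladium-catalysed cyclocarbonylation: the C6 alkoxycarbonyl–palladium species adds syn across the terminal alkyne and protonolysis releases the α-methylene-γ-butyrolactone; C6 and C7 are untouched, so the trans ring fusion is inherited from step 14.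

Step 16
Reactants: 19 (4S,5R)-4-{(1R)-1-[(tert-butyldimethylsilyl)oxy]-3-methylbut-3-en-1-yl}-3-methylidene-5-{[(4S,5S)-2,2,4-trimethyl-5-(prop-2-en-1-yl)-1,3-dioxolan-4-yl]methyl}oxolan-2-one
Product: 20 (1(10)Z,3S,4S,6R,7S,8R)-8-[(tert-butyldimethylsilyl)oxy]-3,4-(isopropylidenedioxy)germacra-1(10),11(13)-dien-12,6-olide
Conditions: second-generation Hoveyda–Grubbs catalyst RuCl2(H2IMes)(=CH-C6H4-2-O-i-Pr) (15 mol %), toluene (1 mM), 100 °C
Reagents that add atoms: none
Why: Ring-closing olefin metathesis of the monosubstituted and the 1,1-disubstituted alkene with loss of ethene; the trisubstituted C1=C10 bond forms Z because the E-cyclodecene is much more strained, and closure onto the electron-poor α-methylene group would need a bridgehead olefin.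

Step 17
Reactants: 20 (1(10)Z,3S,4S,6R,7S,8R)-8-[(tert-butyldimethylsilyl)oxy]-3,4-(isopropylidenedioxy)germacra-1(10),11(13)-dien-12,6-olide
Product: 21 (1(10)Z,3S,4S,6R,7R,8R)-8-hydroxy-3,4-(isopropylidenedioxy)germacra-1(10),11(13)-dien-12,6-olide
Conditions: HF·pyridine, pyridine, THF, 0 → 23 °C
Reagents that add atoms: none
Why: Fluoride-mediated silyl ether cleavage under non-basic conditions, which avoids alkoxide-induced translactonisation to the 12,8-olide and leaves the acetonide in place (the C7 descriptor changes only through CIP priorities).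

Step 18
Reactants: 21 (1(10)Z,3S,4S,6R,7R,8R)-8-hydroxy-3,4-(isopropylidenedioxy)germacra-1(10),11(13)-dien-12,6-olide; 16 (2Z)-2-methylbut-2-enoic 2,4,6-trichlorobenzoic anhydride
Product: 22 (1(10)Z,3S,4S,6R,7R,8R)-3,4-(isopropylidenedioxy)-8-{[(2Z)-2-methylbut-2-enoyl]oxy}germacra-1(10),11(13)-dien-12,6-olide
Conditions: 16 (3 equiv), NaHCO3 (solid), toluene, 90 °C
Reagents that add atoms: none
Why: Yamaguchi-type acylation at the less hindered angeloyl carbonyl of the mixed anhydride; the absence of amine or DMAP keeps the Z geometry of the angelate, and C8 reacts with retention.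

Step 19
Reactants: 22 (1(10)Z,3S,4S,6R,7R,8R)-3,4-(isopropylidenedioxy)-8-{[(2Z)-2-methylbut-2-enoyl]oxy}germacra-1(10),11(13)-dien-12,6-olide
Product: 23 (1(10)Z,3S,4S,6R,7R,8R)-3,4-dihydroxy-8-{[(2Z)-2-methylbut-2-enoyl]oxy}germacra-1(10),11(13)-dien-12,6-olide
Conditions: AcOH/H2O (4:1), 45 °C
Reagents that add atoms: none
Why: Mild acid hydrolysis of the acetonide, done before the acid-sensitive oxirane exists; esters and the lactone are stable under these conditions.

Step 20
Reactants: 23 (1(10)Z,3S,4S,6R,7R,8R)-3,4-dihydroxy-8-{[(2Z)-2-methylbut-2-enoyl]oxy}germacra-1(10),11(13)-dien-12,6-olide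
Product: 24 (1R,3S,4S,6R,7S,8R,10S)-1,10-epoxy-3,4-dihydroxy-8-{[(2Z)-2-methylbut-2-enoyl]oxy}germacr-11(13)-en-12,6-olide (CNP0113954.1)
Conditions: VO(acac)2 (5 mol %), t-BuOOH (1.5 equiv), CH2Cl2, 0 °C
Reagents that add atoms: tert-butyl hydroperoxide, CC(C)(C)OO
Why: Vanadium-catalysed hydroxyl-directed epoxidation of a homoallylic alcohol: the C3 hydroxyl binds the vanadium peroxide and delivers oxygen to the olefin face on its own side, which sets C1 (R) and C10 (S) as the cis-oxirane; the two conjugated alkenes are not attacked.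

## Compound list

1 | 3-methylideneoxolan-2-one | C=C1CCOC1=O | starting material
2 | 3-methylideneoxolan-2-ol | C=C1CCOC1O | intermediate
3 | rac-3-methylidenehept-6-ene-1,4-diol | C=CCC(O)C(=C)CCO | intermediate
4 | rac-4-hydroxy-3-methylidenehept-6-en-1-yl 2,2-dimethylpropanoate | C=CCC(O)C(=C)CCOC(=O)C(C)(C)C | intermediate
5 | 2-{(2R)-2-[(1S)-1-hydroxybut-3-en-1-yl]oxiran-2-yl}ethyl 2,2-dimethylpropanoate | C=CC[C@H](O)[C@@]1(CCOC(=O)C(C)(C)C)CO1 | intermediate
6 | (3S,4S)-3-methylhept-6-ene-1,3,4-triol | OCC[C@](C)(O)[C@@H](O)CC=C | intermediate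
7 | 2-[(4S,5S)-2,2,4-trimethyl-5-(prop-2-en-1-yl)-1,3-dioxolan-4-yl]ethan-1-ol | C=CC[C@@H]1OC(C)(C)O[C@@]1(C)CCO | intermediate
8 | methyl (2R)-oxirane-2-carboxylate | COC(=O)[C@H]1CO1 | starting material
9 | methyl (2R)-2-hydroxy-4-methylpent-4-enoate | COC(=O)[C@H](O)CC(C)=C | intermediate
10 | methyl (2R)-2-[(tert-butyldimethylsilyl)oxy]-4-methylpent-4-enoate | COC(=O)[C@H](O[Si](C)(C)C(C)(C)C)CC(C)=C | intermediate
11 | (2R)-2-[(tert-butyldimethylsilyl)oxy]-N-methoxy-N,4-dimethylpent-4-enamide | CON(C)C(=O)[C@H](O[Si](C)(C)C(C)(C)C)CC(C)=C | intermediate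
12 | (4R)-4-[(tert-butyldimethylsilyl)oxy]-6-methyl-1-(trimethylsilyl)hept-6-en-1-yn-3-one | C[Si](C)(C)C#CC(=O)[C@H](O[Si](C)(C)C(C)(C)C)CC(C)=C | intermediate
13 | (3S,4R)-4-[(tert-butyldimethylsilyl)oxy]-6-methyl-1-(trimethylsilyl)hept-6-en-1-yn-3-ol | C[Si](C)(C)C#C[C@H](O)[C@H](O[Si](C)(C)C(C)(C)C)CC(C)=C | intermediate
14 | methyl (3S,4R)-4-[(tert-butyldimethylsilyl)oxy]-6-methyl-1-(trimethylsilyl)hept-6-en-1-yn-3-yl carbonate | C[Si](C)(C)C#C[C@H](OC(=O)OC)[C@H](O[Si](C)(C)C(C)(C)C)CC(C)=C | intermediate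
15 | (2Z)-2-methylbut-2-enoic acid (angelic acid) | C/C=C(/C)C(=O)O | starting material
16 | (2Z)-2-methylbut-2-enoic 2,4,6-trichlorobenzoic anhydride | C/C=C(/C)C(=O)OC(=O)c1c(Cl)cc(Cl)cc1Cl | intermediate
17 | (2R,3S,4R)-4-[(tert-butyldimethylsilyl)oxy]-6-methyl-1-[(4S,5S)-2,2,4-trimethyl-5-(prop-2-en-1-yl)-1,3-dioxolan-4-yl]-3-[(trimethylsilyl)ethynyl]hept-6-en-2-ol | C=CC[C@@H]1OC(C)(C)O[C@@]1(C)C[C@@H](O)[C@H](C#C[Si](C)(C)C)[C@H](O[Si](C)(C)C(C)(C)C)CC(C)=C | intermediate
18 | (2R,3S,4R)-4-[(tert-butyldimethylsilyl)oxy]-3-ethynyl-6-methyl-1-[(4S,5S)-2,2,4-trimethyl-5-(prop-2-en-1-yl)-1,3-dioxolan-4-yl]hept-6-en-2-ol | C=CC[C@@H]1OC(C)(C)O[C@@]1(C)C[C@@H](O)[C@H](C#C)[C@H](O[Si](C)(C)C(C)(C)C)CC(C)=C | intermediate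
19 | (4S,5R)-4-{(1R)-1-[(tert-butyldimethylsilyl)oxy]-3-methylbut-3-en-1-yl}-3-methylidene-5-{[(4S,5S)-2,2,4-trimethyl-5-(prop-2-en-1-yl)-1,3-dioxolan-4-yl]methyl}oxolan-2-one | C=CC[C@@H]1OC(C)(C)O[C@@]1(C)C[C@H]2OC(=O)C(=C)[C@@H]2[C@H](O[Si](C)(C)C(C)(C)C)CC(C)=C | intermediate
20 | (1(10)Z,3S,4S,6R,7S,8R)-8-[(tert-butyldimethylsilyl)oxy]-3,4-(isopropylidenedioxy)germacra-1(10),11(13)-dien-12,6-olide | C=C1C(=O)O[C@@H]2C[C@]3(C)OC(C)(C)O[C@H]3C/C=C(C)\C[C@@H](O[Si](C)(C)C(C)(C)C)[C@@H]12 | intermediate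
21 | (1(10)Z,3S,4S,6R,7R,8R)-8-hydroxy-3,4-(isopropylidenedioxy)germacra-1(10),11(13)-dien-12,6-olide | C=C1C(=O)O[C@@H]2C[C@]3(C)OC(C)(C)O[C@H]3C/C=C(C)\C[C@@H](O)[C@@H]12 | intermediate
22 | (1(10)Z,3S,4S,6R,7R,8R)-3,4-(isopropylidenedioxy)-8-{[(2Z)-2-methylbut-2-enoyl]oxy}germacra-1(10),11(13)-dien-12,6-olide | C=C1C(=O)O[C@@H]2C[C@]3(C)OC(C)(C)O[C@H]3C/C=C(C)\C[C@@H](OC(=O)/C(C)=C\C)[C@@H]12 | intermediate
23 | (1(10)Z,3S,4S,6R,7R,8R)-3,4-dihydroxy-8-{[(2Z)-2-methylbut-2-enoyl]oxy}germacra-1(10),11(13)-dien-12,6-olide | C=C1C(=O)O[C@@H]2C[C@](C)(O)[C@@H](O)C/C=C(C)\C[C@@H](OC(=O)/C(C)=C\C)[C@@H]12 | intermediate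
24 | (1R,3S,4S,6R,7S,8R,10S)-1,10-epoxy-3,4-dihydroxy-8-{[(2Z)-2-methylbut-2-enoyl]oxy}germacr-11(13)-en-12,6-olide | C=C1C(=O)O[C@@H]2C[C@](C)(O)[C@@H](O)C[C@H]3O[C@@]3(C)C[C@@H](OC(=O)/C(C)=C\C)[C@@H]12 | target

## Step count and risks

Total step count: 20. Longest linear sequence: 13 (steps 1–6 then 14–20; the East line, steps 7–12 then 14–20, is equally long), which is 0.65 of the total.

The three steps most likely to fail:

**Step 14 (the proposed new union).** The iridium chemistry has no precedent with a chiral secondary propargylic carbonate; chirality transfer could erode or the donor could eliminate. The fallback uses known chemistry and sets out from 7 and 13. Alcohol 7 is oxidised (Dess–Martin periodinane, NaHCO3, CH2Cl2) to 2-[(4S,5S)-2,2,4-trimethyl-5-(prop-2-en-1-yl)-1,3-dioxolan-4-yl]acetaldehyde F1. Alcohol 13 is converted (MsCl, Et3N, CH2Cl2, −78 °C) into (3S,4R)-4-[(tert-butyldimethylsilyl)oxy]-6-methyl-1-(trimethylsilyl)hept-6-en-1-yn-3-yl methanesulfonate F2. The two are joined by the Marshall reaction (Pd(OAc)2 5 mol %, PPh3 5 mol %, Et2Zn 3 equiv, THF, −78 to −20 °C): zerovalent palladium opens F2 anti-SN2′, transmetallation gives the allenylzinc, and this adds to F1 through a cyclic SE2′ transition state to give the anti adduct with the same net inversion at C7. The fallback comes back to the route at 17, which is then methanolysed (K2CO3, MeOH) to 18.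

**Step 16 (ring-closing metathesis).** A ten-membered ring with a trisubstituted olefin, trans-fused to the lactone, may close slowly, oligomerise, or react at the α-methylene group. The fallback closes the carbocycle before the lactone and sets out from 17, isolated by leaving out the methanolysis stage of step 14. Metathesis of 17 with the same ruthenium catalyst, where the alkyne is blocked by silicon and the lactone strain is absent, gives (1(10)Z,3S,4S,6R,7S,8R)-8-[(tert-butyldimethylsilyl)oxy]-3,4-(isopropylidenedioxy)-7-[(trimethylsilyl)ethynyl]-11,12,13-trinorgermacr-1(10)-en-6-ol F3. K2CO3 in MeOH then gives (1(10)Z,3S,4S,6R,7S,8R)-8-[(tert-butyldimethylsilyl)oxy]-7-ethynyl-3,4-(isopropylidenedioxy)-11,12,13-trinorgermacr-1(10)-en-6-ol F4. Cyclocarbonylation under the conditions of step 15 brings the fallback back to the route at 20.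

**Step 20 (directed epoxidation).** Facial selectivity rests on hydroxyl delivery in a flexible ten-membered ring, the tertiary C4 hydroxyl could direct to the other face, and the epoxy diol could open transannularly under Lewis acid. The fallback sets out from 23 and arrives at 24 by a reagent-controlled dioxirane epoxidation instead: Shi's fructose-derived ketone (the enantiomer matched to the required face), KHSO5, buffered aqueous MeCN, 0 °C. The face is then chosen by the chiral ketone and not by the substrate, and the electron-poor alkenes are untouched. It makes no new compound (F0).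

## Further compounds

F1 | step 14 | 2-[(4S,5S)-2,2,4-trimethyl-5-(prop-2-en-1-yl)-1,3-dioxolan-4-yl]acetaldehyde | C=CC[C@@H]1OC(C)(C)O[C@@]1(C)CC=O
F2 | step 14 | (3S,4R)-4-[(tert-butyldimethylsilyl)oxy]-6-methyl-1-(trimethylsilyl)hept-6-en-1-yn-3-yl methanesulfonate | C[Si](C)(C)C#C[C@H](OS(C)(=O)=O)[C@H](O[Si](C)(C)C(C)(C)C)CC(C)=C
F3 | step 16 | (1(10)Z,3S,4S,6R,7S,8R)-8-[(tert-butyldimethylsilyl)oxy]-3,4-(isopropylidenedioxy)-7-[(trimethylsilyl)ethynyl]-11,12,13-trinorgermacr-1(10)-en-6-ol | C[Si](C)(C)C#C[C@H]1[C@H](O)C[C@]2(C)OC(C)(C)O[C@H]2C/C=C(C)\C[C@H]1O[Si](C)(C)C(C)(C)C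
F4 | step 16 | (1(10)Z,3S,4S,6R,7S,8R)-8-[(tert-butyldimethylsilyl)oxy]-7-ethynyl-3,4-(isopropylidenedioxy)-11,12,13-trinorgermacr-1(10)-en-6-ol | C#C[C@H]1[C@H](O)C[C@]2(C)OC(C)(C)O[C@H]2C/C=C(C)\C[C@H]1O[Si](C)(C)C(C)(C)C
F0 | step 20 | none | none
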